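## Structural features

The target is an isoflavone: a 4H-chromen-4-one whose benzo ring (ring A) is fused through C4a and C8a to the pyranone (ring C), with a 3,4-dimethoxyphenyl group (ring B) bonded to C3. Ring A carries one substituent, a prenyl (3-methylbut-2-enyl) ether at C7, which is meta to the ring oxygen O1 and para to C4a. There is no stereocenter, so the problem is one of connectivity and regiochemistry only. The fragile parts are the prenyl ether (sensitive to acid, to hydrogenation and to zerovalent palladium) and the C2=C3 bond of ring C (open to nucleophiles at C2, with ring opening by alkoxide or hydroxide, and to over-reduction to the isoflavanone). The real difficulty is to close ring C with the aryl group at C3 rather than C2 and with the correct orientation towards the C7 oxygen. The key step exploits the fact that O1 and the carbonyl carbon C4 are attached to the adjacent ring A carbons C8a and C4a. An aryne across C4a–C8a can therefore take an oxygen nucleophile at C8a and an acyl electrophile at C4a from a single partner that already holds O1, C2, C3, C4 and ring B.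

## Logic of the disconnections

16 is cut at the ether bond between O7 and the CH2 of the prenyl group, giving 14 and 15. The prenyl ether would not survive the hydrogenation planned earlier, and its allylic C–H bonds and alkene are liabilities towards organolithiums and arynes, so it goes on last. This leaves a phenol with one nucleophilic site. The forward step must be an O-alkylation under a base mild enough not to open ring C.

14 is traced back to 13 without cutting a skeletal bond: a chlorine is added at C5 and a benzyl group on O7. The chlorine is there only to steer the ring-forming step and the benzyl group only to mask the phenol from organolithium reagents. Both are removable by hydrogen on palladium in one operation. The demand is that this reduction stops before the C2=C3 bond is touched.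

13 is cut at O1–C8a and at C4–C4a, which gives 5 and 8; in the forward sense these react through 9, 10, 11 and 12. The two bonds are neighbours on ring A, which is the pattern an aryne delivers, and the cut removes ring C completely. What remains is a symmetrical trihalobenzene and a three-carbon piece that already carries ring B. The forward step needs three selectivities: addition to the aryne carbon remote from chlorine, attack through the enolate oxygen rather than carbon, and a cis arrangement of enol oxygen and ester so that the aryl anion can close the ring.

5 is cut at the C–I bond to give 3 (forward through 4), and 3 at the benzylic O–CH2 bond to give 1 and 2. The C–H of 3 flanked by both chlorines is the most acidic ring position, and the symmetry of 1 means no regiochemical question arises in the etherification. The demand is a base that leaves the benzylic CH2 and the C–H next to oxygen alone, and a metalated arene that does not lose metal chloride before the iodine arrives.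

8 is cut at the bond between its formyl-derived carbon (the future C2) and the α-carbon (the future C3), giving 6 and a formate ester as one-carbon donor; the forward reaction passes through 7. This is a crossed Claisen retron and leads to a commercial arylacetate. The demand is matching of base and formate to the methyl ester so that no ester exchange occurs, and isolation of the chelated Z enol.

## Other disconnections considered

Alternative 1: The cut is at C3–C4, with the C2=C3 bond made afterwards by loss of water. In the forward step a thiazolium-derived carbene with an amidine base converts the aldehyde of the keto aldehyde A1 into a Breslow intermediate. This adds to the tethered aryl ketone and closes ring C as the racemic tertiary ketol A2, and dehydration of A2 then gives the target.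
- In favour: the intramolecular aldehyde–ketone benzoin reaction to 3-hydroxychroman-4-ones is an established reaction class. The prenyl ether is carried from the start, so there is no protecting group, no halogen and no hydrogenation. Ring A regiochemistry is fixed by the substitution of the starting aldehyde.
- Against: the hydroxyl of A2 sits on the carbon α to the ketone and the C2 hydrogens are not acidified, so water cannot leave by an E1cB path. Activation or acid is needed, acid endangers the prenyl ether, and a cation at C3 invites ketol or aryl shifts. The amidine base may also enolise the aryloxy ketone of A1 and start an aldol closure to a benzofuran. The electron-rich aldehyde and ketone are both sluggish partners.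
- Comparison: A1 should be available in two O-alkylations, so about four steps stand against six. On step economy this alternative is the better plan, and on mechanistic precedent for ring closure it is also better. The chosen plan is stronger only in that its last steps are mild and the prenyl group never meets acid. The stereocenter of A2 is made and destroyed, which costs nothing.

Alternative 2: The cut removes C3 with ring B as a one-carbon unit, breaking C2–C3 and C3–C4. In the forward step, warming the chlorodiazirine A4 releases an arylchlorocarbene that cyclopropanates the enol ether double bond of the bis-silyl benzofuran A3. The chlorocyclopropane opens with loss of chloride and of the enol silyl group, and the furan expands to the pyranone A5. Desilylation and O-prenylation of A5 would finish the synthesis.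
- In favour: the plan is convergent, ring A regiochemistry is preset in A3, and no directing halogen or hydrogenation is needed. On the end-game it is the equal of the chosen plan or better. Four to five steps make it at least equal in step count.
- Against: chlorodiazirines with electron-rich aryl groups are hard to make and store and are energetic. The donor-stabilised carbene is less electrophilic and prone to self-reaction. A3 is moisture-sensitive. The one-carbon insertion into a benzofuran enol ether is itself without firm precedent.
- Comparison: mechanistically it is no more certain than the chosen plan; both rest on an extrapolation. The chosen plan uses only stable, storable intermediates.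

Alternative 3: The cut is at C4–C4a only. In the forward step the acrylic acid A6 is ionised in Eaton's reagent (P2O5 in CH3SO3H) to an acylium ion, which acylates the aryloxy ring at the position para to the free hydroxyl and gives A7. A7 is the same compound as 14 and would be prenylated as in the chosen plan.
- In favour: the closure is a classical Friedel–Crafts acylation with much precedent for aryloxy acids. No organometallic reagent, halogen or hydrogenation is involved. In precedent it is better than the chosen plan, and in the final step it is equal.
- Against: the ring carbon between the two oxygens is also activated, so the 5-hydroxy isomer can form, and only sterics oppose it. The chosen plan settles this point with the chlorine. The aryloxyacrylic acid is an enol ether that hot strong acid can hydrolyse. Ring B is the most electron-rich arene present and may be acylated intermolecularly. Making A6 from 8 needs activation, a mono-selective vinylic substitution by a meta-dihydroxybenzene and an ester hydrolysis.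
- Comparison: the step count comes to about six, equal to the chosen plan. It forms O1–C2 and C4–C4a in separate steps, where the chosen plan forms O1–C8a and C4–C4a together.

Key step: step 4

Remark on the chemistry: an atom-by-atom check confirms that oxygen addition at the aryne carbon remote from chlorine places chlorine at C5 and benzyloxy at C7 of 13, and that 8 must be the Z enol (hydroxyl cis to the ester). The precursor design is refined in two ways: 10 and 9 are made in separate flasks so that n-BuLi meets neither the enol nor the ester, and 5 is made through the arylmagnesium 4, which cannot lose metal chloride before the iodine quench.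

## Route

Step 1
Reactants: 1 3,5-dichlorophenol; 2 benzyl bromide
Product: 3 1-(benzyloxy)-3,5-dichlorobenzene
Conditions: K2CO3, DMF, rt
Reagents that add atoms: none
Why: Williamson ether synthesis; the acidic dichlorophenol is fully ionised by carbonate and the phenoxide displaces bromide from the benzylic carbon by SN2, with no competing site in the symmetrical phenol.

Step 2
Reactants: 3 1-(benzyloxy)-3,5-dichlorobenzene
Product: 5 5-(benzyloxy)-1,3-dichloro-2-iodobenzene, via arylmagnesium chloride 4 (not isolated)
Conditions: TMPMgCl·LiCl [(2,2,6,6-tetramethylpiperidin-1-yl)magnesium chloride–lithium chloride], THF, 25 °C; then I2, THF, 0 °C to rt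
Reagents that add atoms: iodine, II
Why: Directed deprotonative magnesiation of a polyhaloarene with a hindered magnesium amide at the ring C–H flanked by two chlorines, the most acidic position, followed by iodolysis of the C–Mg bond; the amide base should leave the benzylic CH2 alone, and unlike an ortho-chloroaryllithium the ortho-chloroarylmagnesium chloride 4 should not lose metal chloride at these temperatures, so no aryne can leak before the iodine quench.

Step 3
Reactants: 6 methyl (3,4-dimethoxyphenyl)acetate
Product: 8 methyl (2Z)-2-(3,4-dimethoxyphenyl)-3-hydroxyprop-2-enoate, via potassium enolate 7 (not isolated)
Conditions: HCO2Me, KOMe, THF, 0 °C to rt; then dilute HCl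
Reagents that add atoms: methyl formate, COC=O
Why: Crossed Claisen condensation (C-formylation) driven by formation of the stabilised potassium enolate 7; methoxide and methyl formate both match the methyl ester so no ester scrambling can occur, and acidification should give the hydrogen-bonded Z enol.

Step 4
Reactants: 5 5-(benzyloxy)-1,3-dichloro-2-iodobenzene; 8 methyl (2Z)-2-(3,4-dimethoxyphenyl)-3-hydroxyprop-2-enoate
Product: 13 7-(benzyloxy)-5-chloro-3-(3,4-dimethoxyphenyl)chromen-4-one, via sodium enolate 9 (not isolated), via aryllithium 10 (not isolated), via aryne 11 (not isolated), via aryl anion 12 (not isolated)
Conditions: 8, NaH, THF, 0 °C (gives 9, 2 equiv); 5, n-BuLi, THF, –78 °C (gives 10); cold 10 added slowly to 9 at –20 °C, then 0 °C; aq. NH4Cl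
Reagents that add atoms: none
Why: Proposed new method: iodine–lithium exchange on 5 should outrun any attack of n-BuLi on the benzyl ether at –78 °C, and 10 should persist until it enters the warmer enolate solution, where loss of LiCl (either chlorine, the two being equivalent) gives aryne 11. The enolate oxygen of 9 is expected to add to the aryne carbon remote from chlorine (the future C8a), because the chlorine polarises and distorts the triple bond so that the carbanion develops on the carbon next to it (the future C4a); this ortho-halogen effect should outweigh the weak opposite bias of the benzyloxy group. Aryl anion 12 then attacks the cis ester carbonyl in a 6-exo-trig addition and the tetrahedral intermediate expels methoxide, so ring C closes by intramolecular acyl substitution with O1–C8a and C4–C4a formed in one operation. The closest known reaction type is the annulation of arynes with salicylate esters to xanthones, of which 9 is the open-chain counterpart, combined with the distal addition of nucleophiles to 3-haloarynes. Attack through oxygen rather than carbon is required; it is favoured because the enolate carbon is fully substituted and conjugated with ring B while the oxygen end is unhindered, but this is the unproven point. The Z geometry needed for closure should be held by sodium chelation between the enolate oxygen and the ester carbonyl. Slow addition of 10 to an excess of 9 keeps 10 from adding to 11, and making 10 from the purified iodide rather than with an amide base keeps amines, which trap arynes, out of the flask. No stereocenter is formed.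

Step 5
Reactants: 13 7-(benzyloxy)-5-chloro-3-(3,4-dimethoxyphenyl)chromen-4-one
Product: 14 3-(3,4-dimethoxyphenyl)-7-hydroxychromen-4-one
Conditions: H2 (1 atm), Pd/C (10% Pd), NaOAc, THF–MeOH, rt
Reagents that add atoms: none
Why: Hydrogenolysis of the benzyl ether and hydrodechlorination of the aryl chloride, which lies peri to the carbonyl and is therefore activated, on the same catalyst; NaOAc takes up the HCl that would otherwise poison the catalyst, and the reaction is stopped once both groups are gone so that C2=C3 is spared.

Step 6
Reactants: 14 3-(3,4-dimethoxyphenyl)-7-hydroxychromen-4-one; 15 prenyl bromide (1-bromo-3-methylbut-2-ene)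
Product: 16 3-(3,4-dimethoxyphenyl)-7-(3-methylbut-2-enyloxy)chromen-4-one (7-prenyloxy-3',4'-dimethoxyisoflavone)
Conditions: K2CO3, acetone, reflux
Reagents that add atoms: none
Why: Williamson O-alkylation of the acidic 7-hydroxyl (a vinylogous carboxylic acid) by SN2 at the primary carbon of prenyl bromide; carbonate in acetone is too mild to open ring C and there is no second nucleophilic site.

## Compound list

1 | 3,5-dichlorophenol | Oc1cc(Cl)cc(Cl)c1 | starting material
2 | benzyl bromide | BrCc1ccccc1 | starting material
3 | 1-(benzyloxy)-3,5-dichlorobenzene | Clc1cc(Cl)cc(OCc2ccccc2)c1 | intermediate
4 | [4-(benzyloxy)-2,6-dichlorophenyl]magnesium chloride | Cl[Mg]c1c(Cl)cc(OCc2ccccc2)cc1Cl | intermediate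
5 | 5-(benzyloxy)-1,3-dichloro-2-iodobenzene | Clc1cc(OCc2ccccc2)cc(Cl)c1I | intermediate
6 | methyl (3,4-dimethoxyphenyl)acetate | COC(=O)Cc1ccc(OC)c(OC)c1 | starting material
7 | potassium (1Z)-2-(3,4-dimethoxyphenyl)-3-methoxy-3-oxoprop-1-en-1-olate | COC(=O)/C(=C\[O-])c1ccc(OC)c(OC)c1.[K+] | intermediate
8 | methyl (2Z)-2-(3,4-dimethoxyphenyl)-3-hydroxyprop-2-enoate | COC(=O)/C(=C\O)c1ccc(OC)c(OC)c1 | intermediate
9 | sodium (1Z)-2-(3,4-dimethoxyphenyl)-3-methoxy-3-oxoprop-1-en-1-olate | COC(=O)/C(=C\[O-])c1ccc(OC)c(OC)c1.[Na+] | intermediate
10 | [4-(benzyloxy)-2,6-dichlorophenyl]lithium | [Li]c1c(Cl)cc(OCc2ccccc2)cc1Cl | intermediate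
11 | 5-(benzyloxy)-3-chlorobenzyne (1-benzyloxy-3-chloro-4,5-didehydrobenzene) | ClC1=CC(OCc2ccccc2)=CC#C1 | intermediate
12 | methyl (2Z)-3-[5-(benzyloxy)-3-chloro-2-sodiophenoxy]-2-(3,4-dimethoxyphenyl)prop-2-enoate | COC(=O)/C(=C\Oc1cc(OCc2ccccc2)cc(Cl)c1[Na])c1ccc(OC)c(OC)c1 | intermediate
13 | 7-(benzyloxy)-5-chloro-3-(3,4-dimethoxyphenyl)chromen-4-one | COc1ccc(-c2coc3cc(OCc4ccccc4)cc(Cl)c3c2=O)cc1OC | intermediate
14 | 3-(3,4-dimethoxyphenyl)-7-hydroxychromen-4-one | COc1ccc(-c2coc3cc(O)ccc3c2=O)cc1OC | intermediate
15 | prenyl bromide (1-bromo-3-methylbut-2-ene) | CC(C)=CCBr | starting material
16 | 3-(3,4-dimethoxyphenyl)-7-(3-methylbut-2-enyloxy)chromen-4-one | COc1ccc(-c2coc3cc(OCC=C(C)C)ccc3c2=O)cc1OC | target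

## Step count and risks

Total step count: 6. Longest linear sequence: 5 steps (steps 1, 2, 4, 5, 6); step 3 feeds into step 4.

Step 4 (key step). The most likely failure is arylation of the enolate through carbon, followed by transfer of the formyl group to the aryl anion, so that the aryne inserts into the C–CHO bond instead of closing ring C. Further risks are consumption of the aryne by 10 or by the liberated methoxide, and O-arylation from a non-chelated enolate geometry in which the aryl anion cannot reach the ester. The fallback uses the established deoxybenzoin chemistry. It sets out from 6, which is saponified (LiOH, aqueous THF) to (3,4-dimethoxyphenyl)acetic acid F1. F1 acylates resorcinol in BF3·OEt2 at about 85 °C to give 1-(2,4-dihydroxyphenyl)-2-(3,4-dimethoxyphenyl)ethanone F2. Treatment of F2 in the same medium with DMF and methanesulfonyl chloride supplies C2 and closes ring C. The fallback comes back to the route at 14, after which step 6 follows unchanged.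

Step 5. The most likely failure is reduction of the C2=C3 bond to the isoflavanone while the slower hydrodechlorination is still incomplete; slowing of the catalyst by chloride is a second risk. The fallback separates the two tasks and avoids hydrogen gas. It sets out from 13, whose chlorine is removed by homogeneous transfer reduction (palladium diacetate, a bulky dialkylbiarylphosphine, HCO2Na, DMF, 80 °C), which acts by oxidative addition at the C–Cl bond and should leave the enone alone. This gives 7-(benzyloxy)-3-(3,4-dimethoxyphenyl)chromen-4-one F3. The benzyl group of F3 is then removed non-reductively with BCl3 and pentamethylbenzene at –78 °C, conditions that should spare the methyl ethers, none of which is next to a carbonyl. The fallback comes back to the route at 14.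

Step 2. The most likely failure is slow or incomplete magnesiation, because the magnesium amide is a much weaker base than a lithium amide; a second risk is metalation at the position between oxygen and chlorine, assisted by coordination of magnesium to the ether oxygen. The fallback changes the protecting-group order and the metal, so that a bulky, non-benzylic silyl ether shields the positions next to oxygen while a lithium amide does the deprotonation at low temperature. It sets out from 1, which is silylated (triisopropylsilyl chloride, imidazole) to (3,5-dichlorophenoxy)triisopropylsilane F4. Lithiation between the chlorines (LDA, THF, –78 °C) gives [2,6-dichloro-4-(triisopropylsilyloxy)phenyl]lithium F5, which is quenched with iodine at –78 °C to (3,5-dichloro-4-iodophenoxy)triisopropylsilane F6. Tetrabutylammonium fluoride frees 3,5-dichloro-4-iodophenol F7, and benzylation with 2 (K2CO3, DMF) comes back to the route at 5.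

## Further compounds

F1 | step 4 | (3,4-dimethoxyphenyl)acetic acid | COc1ccc(CC(=O)O)cc1OC
F2 | step 4 | 1-(2,4-dihydroxyphenyl)-2-(3,4-dimethoxyphenyl)ethanone | COc1ccc(CC(=O)c2ccc(O)cc2O)cc1OC
F3 | step 5 | 7-(benzyloxy)-3-(3,4-dimethoxyphenyl)chromen-4-one | COc1ccc(-c2coc3cc(OCc4ccccc4)ccc3c2=O)cc1OC
F4 | step 2 | (3,5-dichlorophenoxy)triisopropylsilane | CC(C)[Si](Oc1cc(Cl)cc(Cl)c1)(C(C)C)C(C)C
F5 | step 2 | [2,6-dichloro-4-(triisopropylsilyloxy)phenyl]lithium | [Li]c1c(Cl)cc(O[Si](C(C)C)(C(C)C)C(C)C)cc1Cl
F6 | step 2 | (3,5-dichloro-4-iodophenoxy)triisopropylsilane | CC(C)[Si](Oc1cc(Cl)c(I)c(Cl)c1)(C(C)C)C(C)C
F7 | step 2 | 3,5-dichloro-4-iodophenol | Oc1cc(Cl)c(I)c(Cl)c1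
A1 | alternative 1 | 2-[2-(3,4-dimethoxyphenyl)-2-oxoethoxy]-4-(3-methylbut-2-enyloxy)benzaldehyde | COc1ccc(C(=O)COc2cc(OCC=C(C)C)ccc2C=O)cc1OC
A2 | alternative 1 | (racemic) 3-(3,4-dimethoxyphenyl)-3-hydroxy-7-(3-methylbut-2-enyloxy)chroman-4-one | COc1ccc(C2(O)COc3cc(OCC=C(C)C)ccc3C2=O)cc1OC
A3 | alternative 2 | 3,6-bis(tert-butyldimethylsilyloxy)-1-benzofuran | CC(C)(C)[Si](C)(C)Oc1ccc2c(O[Si](C)(C)C(C)(C)C)coc2c1
A4 | alternative 2 | 3-chloro-3-(3,4-dimethoxyphenyl)-3H-diazirine | COc1ccc(C2(Cl)N=N2)cc1OC
A5 | alternative 2 | 7-(tert-butyldimethylsilyloxy)-3-(3,4-dimethoxyphenyl)chromen-4-one | COc1ccc(-c2coc3cc(O[Si](C)(C)C(C)(C)C)ccc3c2=O)cc1OC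
A6 | alternative 3 | (2Z)-2-(3,4-dimethoxyphenyl)-3-(3-hydroxyphenoxy)prop-2-enoic acid | OC(=O)/C(=C\Oc1cccc(O)c1)c1ccc(OC)c(OC)c1
A7 | alternative 3 | 3-(3,4-dimethoxyphenyl)-7-hydroxychromen-4-one | COc1ccc(-c2coc3cc(O)ccc3c2=O)cc1OC
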